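**Retrosynthetic overview**

- The target comes from its 7-O-silyl ether, which comes from a 9-hydroxy-15-oxo-ent-kaur-16-ene by the biogenetic C8–C9 retro-aldol scission plus dehydrogenation of the freed C-8 enolate; this opens rings B and C into the ten-membered ring.
- The 9-hydroxy-ent-kaurane comes from a head-to-tail polyene bicyclization of a geranyl chain (ring A, then ring B), started by H-atom transfer and ended by addition of the C-10 radical to a C-9 ketone, which delivers the 9-OH.
- The cyclization substrate comes from a geranylbarium reagent and a bicyclo[3.2.1]octane keto-aldehyde (rings C and D); the C-7 carbinol is made in this C6–C7 bond formation.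
- The bicycle comes from 4-isopropenylcyclohexanone by ene chlorination, enantiotopic deprotonation/formylation and intramolecular alkylation (ring D); C-17 is masked as a ketone during the radical step.
- Ring order: C (bought), D, A, B, then fragmentation of B/C into the macrocycle.

Assumption: 4-isopropenylcyclohexanone (1) is bought as a catalogue building block; if unavailable it is one acid-mediated ring-opening step from nopinone, the ozonolysis product of β-pinene.

Convention: kaurane numbering is used in all Why lines; α means the face of the C-20 methyl, β the opposite face. In the bicyclo[3.2.1]octanes, IUPAC C-1, C-2, C-5, C-6, C-7, C-8 are kaurane C-8, C-9, C-13, C-16, C-15, C-14.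

**Route**

Step 1
Reactants: 1 4-(prop-1-en-2-yl)cyclohexan-1-one
Product: 2 4-(3-chloroprop-1-en-2-yl)cyclohexan-1-one
Conditions: Ca(OCl)2, CO2 (dry ice), CH2Cl2/H2O, 0 °C
Reagents that add atoms: Ca(OCl)2 [Ca+2].[O-]Cl.[O-]Cl
Why: Ene-type allylic chlorination of the 1,1-disubstituted alkene by HOCl made in the flask, with transposition of the double bond; the ketone is inert and no stereocenter is formed.

Step 2
Reactants: 2 4-(3-chloroprop-1-en-2-yl)cyclohexan-1-one
Product: 5 (1R,5S)-6-methylidene-2-oxobicyclo[3.2.1]octane-1-carbaldehyde, via lithium enolate 3 (not isolated), via formyl enolate 4 (not isolated)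
Conditions: (R,R)-[PhCH(Me)]2NH, n-BuLi, LiCl, THF, −78 °C; CF3CH2OCHO, −78 → 0 °C; then DMPU, NaI (cat.), 40 °C
Reagents that add atoms: 2,2,2-trifluoroethyl formate O=COCC(F)(F)F
Why: Enantioselective deprotonation of the symmetric ketone by the C2-symmetric chiral lithium amide sets C-13 (same sense as the 4-tert-butylcyclohexanone to (S)-enolate case, about 90% ee expected); Claisen-type C-formylation of that regiodefined enolate and intramolecular SN2 C-alkylation by the allylic chloride then close ring D, and the two-atom bridge can only form cis, which fixes C-8.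

Step 3
Reactants: 5 (1R,5S)-6-methylidene-2-oxobicyclo[3.2.1]octane-1-carbaldehyde
Product: 6 (1R,5S)-2,6-dioxobicyclo[3.2.1]octane-1-carbaldehyde
Conditions: O3, CH2Cl2, −78 °C; PPh3
Reagents that add atoms: ozone [O-][O+]=O
Why: Ozonolysis with reductive work-up turns the exocyclic alkene, which would compete in the later hydrogen-atom-transfer step, into the C-16 ketone; aldehyde, ketone and both stereocenters are untouched.

Step 4
Reactants: 6 (1R,5S)-2,6-dioxobicyclo[3.2.1]octane-1-carbaldehyde; 7 geranyl chloride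
Product: 10 (1R,5S)-1-[(1R,3E)-1-(tert-butyldimethylsilyloxy)-4,8-dimethylnona-3,7-dien-1-yl]bicyclo[3.2.1]octane-2,6-dione, via geranylbarium chloride 8 (not isolated), via barium alkoxide 9 (not isolated)
Conditions: BaI2, Li, biphenyl (cat.), THF, rt; 7, −78 °C; 6, −78 °C; then TBSOTf, −78 → −40 °C
Reagents that add atoms: tert-butyldimethylsilyl triflate CC(C)(C)[Si](C)(C)OS(=O)(=O)C(F)(F)F
Why: Yamamoto allylbarium addition attacks through the unsubstituted terminus with retention of the E alkene and prefers the aldehyde over both ketones; Cram-chelate control (Ba between the C-7 and C-9 oxygens, attack anti to the C-15 methylene) is expected to give the 7R carbinol, which is silylated in the same flask.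

Step 5
Reactants: 10 (1R,5S)-1-[(1R,3E)-1-(tert-butyldimethylsilyloxy)-4,8-dimethylnona-3,7-dien-1-yl]bicyclo[3.2.1]octane-2,6-dione
Product: 11 7α-(tert-butyldimethylsilyloxy)-9β-hydroxy-17-nor-ent-kauran-16-one
Conditions: Fe(acac)3 (30 mol %), PhSiH3, EtOH/(CH2OH)2, 60 °C, 0.01 M
Reagents that add atoms: none
Why: Proposed new method: an iron hydride formed from Fe(acac)3 and PhSiH3 transfers H• to C-3 of the terminal trisubstituted alkene (the radical counterpart of the protonation that starts copalyl diphosphate formation), the tertiary C-4 radical adds 6-endo to C-5 through a chair with the 7-OTBS equatorial, the tertiary C-10 radical adds 6-exo to the C-9 ketone, and divalent iron reduces the alkoxyl radical to the alkoxide, which makes the sequence irreversible; the closest known reaction types are the HAT-initiated radical polyene cyclization and the iron hydride reductive alkene–ketone coupling, and the chair sets H-5 cis to H-7 and C-20 trans to H-5, while C-9 follows from the trans-diequatorial ring fusion.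

Step 6
Reactants: 11 7α-(tert-butyldimethylsilyloxy)-9β-hydroxy-17-nor-ent-kauran-16-one
Product: 12 7α-(tert-butyldimethylsilyloxy)-ent-kaur-16-en-9β-ol
Conditions: Ph3PCH3Br, KOtBu, THF, 0 °C → rt
Reagents that add atoms: methyltriphenylphosphonium bromide C[P+](c1ccccc1)(c1ccccc1)c1ccccc1.[Br-]
Why: Wittig methylenation of the cyclopentanone restores C-17 (the classical last step of kaurene syntheses); the tertiary alkoxide and the silyl ether are spectators and no stereocenter changes.

Step 7
Reactants: 12 7α-(tert-butyldimethylsilyloxy)-ent-kaur-16-en-9β-ol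
Product: 14 7α-(tert-butyldimethylsilyloxy)-9β-hydroxy-ent-kaur-16-en-15-one, via allylic alcohol 13 (not isolated)
Conditions: SeO2 (30 mol %), t-BuOOH, CH2Cl2, rt; then MnO2, rt
Reagents that add atoms: tert-butyl hydroperoxide CC(C)(C)OO
Why: Riley-type allylic oxidation (ene reaction then [2,3]-shift) can only take C-15 because C-13 is a bridgehead, and MnO2 then destroys excess peroxide and oxidizes the allylic alcohol to the enone without touching the tertiary 9-OH; the transient C-15 carbinol center is removed again.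

Step 8
Reactants: 14 7α-(tert-butyldimethylsilyloxy)-9β-hydroxy-ent-kaur-16-en-15-one
Product: 18 (5R,7R,10R,13S)-7-(tert-butyldimethylsilyloxy)-8,9-seco-ent-kaura-8(14),16-diene-9,15-dione, via potassium alkoxide 15 (not isolated), via seco enolate 16 (not isolated), via sulfilimine 17 (not isolated)
Conditions: KN(SiMe3)2, THF, −78 → −40 °C; PhS(Cl)=N-t-Bu, −78 °C
Reagents that add atoms: none
Why: The 9-alkoxide undergoes the biogenetic retro-aldol C8–C9 scission (strain release, cross-conjugated enolate), which forms the ten-membered ring and a regiodefined C-8 enolate; Mukaiyama dehydrogenation (α-sulfenylation with the sulfinimidoyl chloride, then syn-elimination toward the ring CH2 at C-14) gives the 8(14)-ene, silyloxide at C-7 being too poor a leaving group for E1cB at −78 °C, and only the C-8 and C-9 stereocenters are lost.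

Step 9
Reactants: 18 (5R,7R,10R,13S)-7-(tert-butyldimethylsilyloxy)-8,9-seco-ent-kaura-8(14),16-diene-9,15-dione
Product: 19 (5R,7R,10R,13S)-7-acetoxy-8,9-seco-ent-kaura-8(14),16-diene-9,15-dione
Conditions: Ac2O, Cu(OTf)2 (5 mol %), CH2Cl2, rt
Reagents that add atoms: acetic anhydride CC(=O)OC(C)=O
Why: Lewis-acid-catalysed direct exchange of the silyl ether for an acetate under non-basic conditions that spare the dienone; the C7–O bond is never broken, so C-7 is retained.

**Compound list**

1 | 4-(prop-1-en-2-yl)cyclohexan-1-one (4-isopropenylcyclohexanone; achiral) | CC(=C)C1CCC(=O)CC1 | starting material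
2 | 4-(3-chloroprop-1-en-2-yl)cyclohexan-1-one (achiral) | ClCC(=C)C1CCC(=O)CC1 | intermediate
3 | lithium (4S)-4-(3-chloroprop-1-en-2-yl)cyclohex-1-en-1-olate | [Li+].[O-]C1=CC[C@@H](C(=C)CCl)CC1 | intermediate
4 | lithium (Z)-[(5S)-5-(3-chloroprop-1-en-2-yl)-2-oxocyclohexylidene]methanolate | [Li+].[O-]/C=C1/C[C@@H](C(=C)CCl)CCC1=O | intermediate
5 | (1R,5S)-6-methylidene-2-oxobicyclo[3.2.1]octane-1-carbaldehyde | C=C1C[C@]2(C[C@@H]1CCC2=O)C=O | intermediate
6 | (1R,5S)-2,6-dioxobicyclo[3.2.1]octane-1-carbaldehyde | O=C1C[C@]2(C[C@@H]1CCC2=O)C=O | intermediate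
7 | geranyl chloride, (2E)-1-chloro-3,7-dimethylocta-2,6-diene | ClC/C=C(\C)CCC=C(C)C | starting material
8 | geranylbarium chloride, C10H17BaCl | [Ba+2].[Cl-].[CH2-]/C=C(\C)CCC=C(C)C | intermediate
9 | barium chloride (1R,3E)-1-[(1R,5S)-2,6-dioxobicyclo[3.2.1]octan-1-yl]-4,8-dimethylnona-3,7-dien-1-olate | O=C1C[C@]2(C[C@@H]1CCC2=O)[C@H]([O-])C/C=C(\C)CCC=C(C)C.[Ba+2].[Cl-] | intermediate
10 | (1R,5S)-1-[(1R,3E)-1-(tert-butyldimethylsilyloxy)-4,8-dimethylnona-3,7-dien-1-yl]bicyclo[3.2.1]octane-2,6-dione | O=C1C[C@]2(C[C@@H]1CCC2=O)[C@H](O[Si](C)(C)C(C)(C)C)C/C=C(\C)CCC=C(C)C | intermediate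
11 | 7α-(tert-butyldimethylsilyloxy)-9β-hydroxy-17-nor-ent-kauran-16-one (A/B and B/C trans; C-20 and the C-15/C-16 bridge α; H-5 and 9-OH β; 7-OTBS equatorial) | O=C1C[C@]23C[C@@H]1CC[C@@]3(O)[C@]1(C)CCCC(C)(C)[C@H]1C[C@H]2O[Si](C)(C)C(C)(C)C | intermediate
12 | 7α-(tert-butyldimethylsilyloxy)-ent-kaur-16-en-9β-ol (ring stereochemistry as in 11) | C=C1C[C@]23C[C@@H]1CC[C@@]3(O)[C@]1(C)CCCC(C)(C)[C@H]1C[C@H]2O[Si](C)(C)C(C)(C)C | intermediate
13 | 7α-(tert-butyldimethylsilyloxy)-ent-kaur-16-ene-9β,15-diol (15-OH on the ring D face turned toward C-14; expected major epimer) | C=C1[C@@H](O)[C@]23C[C@@H]1CC[C@@]3(O)[C@]1(C)CCCC(C)(C)[C@H]1C[C@H]2O[Si](C)(C)C(C)(C)C | intermediate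
14 | 7α-(tert-butyldimethylsilyloxy)-9β-hydroxy-ent-kaur-16-en-15-one | C=C1C(=O)[C@]23C[C@@H]1CC[C@@]3(O)[C@]1(C)CCCC(C)(C)[C@H]1C[C@H]2O[Si](C)(C)C(C)(C)C | intermediate
15 | potassium 9-alkoxide of 14 | C=C1C(=O)[C@]23C[C@@H]1CC[C@@]3([O-])[C@]1(C)CCCC(C)(C)[C@H]1C[C@H]2O[Si](C)(C)C(C)(C)C.[K+] | intermediate
16 | potassium C-15 enolate (C-8=C-15) of (5R,7R,10R,13S)-7-(tert-butyldimethylsilyloxy)-8,9-seco-ent-kaur-16-ene-9,15-dione | C=C1C([O-])=C2C[C@@H]1CCC(=O)[C@]1(C)CCCC(C)(C)[C@H]1C[C@H]2O[Si](C)(C)C(C)(C)C.[K+] | intermediate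
17 | C-8 S-phenyl-N-tert-butylsulfilimine of the seco-dione (formed as a mixture at C-8 and at sulfur; both centers are lost on elimination) | C=C1C(=O)C2(C[C@@H]1CCC(=O)[C@]1(C)CCCC(C)(C)[C@H]1C[C@H]2O[Si](C)(C)C(C)(C)C)S(=NC(C)(C)C)c1ccccc1 | intermediate
18 | (5R,7R,10R,13S)-7-(tert-butyldimethylsilyloxy)-8,9-seco-ent-kaura-8(14),16-diene-9,15-dione | C=C1C(=O)C2=C[C@@H]1CCC(=O)[C@]1(C)CCCC(C)(C)[C@H]1C[C@H]2O[Si](C)(C)C(C)(C)C | intermediate
19 | (5R,7R,10R,13S)-7-acetoxy-8,9-seco-ent-kaura-8(14),16-diene-9,15-dione (CNP0421845.1) | C=C1C(=O)C2=C[C@@H]1CCC(=O)[C@]1(C)CCCC(C)(C)[C@H]1C[C@H]2OC(C)=O | target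

**Step count and risks**

Total step count: 9. Longest linear sequence: 9 steps (from 1; geranyl chloride 7 enters at step 4).

The three steps most likely to fail:

Step 5, the iron hydride polyene bicyclization ending on the ketone. It is the least precedented step. Hydrogen-atom transfer may start at the internal alkene, the C-10 radical may be reduced before it reaches the ketone, and the ring B chair that leads to the ent-kaurane (7-OTBS equatorial, C-20 syn to C-15) may lose to the alternative chair with axial OTBS, which would give the wrong ring A configuration. The fallback sets out from 10 and comes back at 11: ring A is closed first by a proton-initiated cationic cyclization of the geranyl unit (ClSO3H in 2-nitropropane at −78 °C, or SnCl4), stopped at the exocyclic alkene to give the γ-cyclogeranyl-type monocycle F1. Its single 1,1-disubstituted alkene then undergoes the established iron hydride reductive alkene–ketone coupling (Fe(acac)3, PhSiH3) onto the C-9 ketone, which closes ring B and gives 11.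

Step 4, the allylbarium addition. The C-7 configuration rests on chelate control on a neopentyl aldehyde whose two faces differ only by the C-14 and C-15 methylenes, so the diastereomer ratio may be low; γ-attack is a second risk. The fallback sets out from 6 and comes back at 11 and takes C-7 out of the addition step: 6 is combined with geranylbarium chloride 8 without regard to facial control to give the C-7 epimeric alcohols F2. Dess–Martin oxidation gives the C-7 ketone F3. The same iron hydride cascade then gives the tetracyclic 7-ketone F4. Me4NBH(OAc)3, bound to the 9β-hydroxyl, delivers hydride to C-7 from the β face and gives the anti diol F5 with the equatorial 7α-OH. Selective silylation of the secondary hydroxyl (TBSOTf, 2,6-lutidine) gives 11.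

Step 8, the fragmentation with dehydrogenation in one flask. The C-8 enolate carries a β-silyloxy group that is aligned for E1cB loss, and the sulfilimine could eliminate toward C-7 instead of C-14. The fallback sets out from 14 and comes back at 18 and separates the two events: the alkoxide fragmentation (KN(SiMe3)2, −78 °C) is quenched at once with AcOH to give the seco-dione F6 as C-8 epimers. Enol selenenylation under acidic conditions (PhSeCl, EtOAc) gives the C-8 selenide F7. Oxidation with H2O2/pyridine and syn-elimination of the selenoxide, which avoids the oxygen-bearing C-7, gives 18.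

Further compounds

F1 | step 5 | (1R,5S)-1-{(1R)-1-(tert-butyldimethylsilyloxy)-2-[2,2-dimethyl-6-methylidenecyclohexyl]ethyl}bicyclo[3.2.1]octane-2,6-dione, ring A closed with H-5 cis to H-7 as in 11 | O=C1C[C@]2(C[C@@H]1CCC2=O)[C@H](O[Si](C)(C)C(C)(C)C)C[C@H]1C(=C)CCCC1(C)C
F2 | step 4 | (1R,5S)-1-[(3E)-1-hydroxy-4,8-dimethylnona-3,7-dien-1-yl]bicyclo[3.2.1]octane-2,6-dione, mixture of C-7 epimers | O=C1C[C@]2(C[C@@H]1CCC2=O)C(O)C/C=C(\C)CCC=C(C)C
F3 | step 4 | (1S,5S)-1-[(3E)-4,8-dimethylnona-3,7-dienoyl]bicyclo[3.2.1]octane-2,6-dione | O=C1C[C@]2(C[C@@H]1CCC2=O)C(=O)C/C=C(\C)CCC=C(C)C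
F4 | step 4 | 9β-hydroxy-17-nor-ent-kaurane-7,16-dione | O=C1C[C@]23C[C@@H]1CC[C@@]3(O)[C@]1(C)CCCC(C)(C)[C@H]1CC2=O
F5 | step 4 | 7α,9β-dihydroxy-17-nor-ent-kauran-16-one | O=C1C[C@]23C[C@@H]1CC[C@@]3(O)[C@]1(C)CCCC(C)(C)[C@H]1C[C@H]2O
F6 | step 8 | (5R,7R,10R,13S)-7-(tert-butyldimethylsilyloxy)-8,9-seco-ent-kaur-16-ene-9,15-dione, C-8 epimers | C=C1C(=O)C2C[C@@H]1CCC(=O)[C@]1(C)CCCC(C)(C)[C@H]1C[C@H]2O[Si](C)(C)C(C)(C)C
F7 | step 8 | 8-(phenylselanyl) derivative of F6, C-8 epimers | C=C1C(=O)C2(C[C@@H]1CCC(=O)[C@]1(C)CCCC(C)(C)[C@H]1C[C@H]2O[Si](C)(C)C(C)(C)C)[Se]c1ccccc1
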